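**Retrosynthetic overview**

1. Feature: the tetrahydrofuran half (O1–C2–C3–C4–C5, ring C on C2, ring D as benzyl on C4) and the aryltetralin half (C1'–C2'–C3'–C4'–C4a'–C8a', ring B on C1', fused ring A) are constitutional isomers with identical configuration at C3/C2' and C4/C3'. The target is therefore read as a 5,5'-linked pair of all-cis (2R,3R,4S) tetrahydrofurans, one of which has switched to a tetralin. Last disconnections: the aryl mesylate on ring C, then C1'–C8a'.
2. The two arms are told apart by their phenols: ring B free (its arm ionises), ring C as mesylate (its arm stays). This difference is built in at the divanillin stage (one benzyl ether, one mesylate), because a late monomesylation among four phenols and four alcohols could not be selective.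
3. Each tetrahydrofuran: O1–C5 by reduction of the lactol that the C2 hydroxyl forms with a C5 aldehyde while the carbon on C3 is still a carboxylic acid, so only one oxygen can close. C2–C3 comes from a two-directional anti-aldol of the dialdehyde; anti is required because closure with retention at C2 turns an anti adduct into the 2,3-cis ring (open-chain intermediates keep the ring locants C2–C5).
4. The C4 carbinol (OH, ring D benzyl, C5) comes from (S)-malic acid by alkylation of its pivalaldehyde dioxolanone with 4-benzyloxy-3-methoxybenzyl bromide.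
5. Ring order: both tetrahydrofuran rings together (steps 11–12), then the tetralin ring (step 16).

Key step: step 16

Remark: the anti-aldol is assumed to follow the chelated-enolate boat model (aldehyde entering the enolate face remote from the auxiliary benzyl group), which is why the (R)-configured oxazolidinone 7 is used.

**Route**

Step 1
Reactants: 1 (S)-malic acid
Product: 2 2-[(2S,4S)-2-tert-butyl-5-oxo-1,3-dioxolan-4-yl]acetic acid (cis)
Conditions: t-BuCHO, TsOH (cat.), H2SO4 (cat.), pentane, reflux, Dean–Stark; recrystallisation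
Reagents that add atoms: pivalaldehyde, CC(C)(C)C=O
Why: Acid-catalysed acetalisation of the α-hydroxy acid unit with pivalaldehyde (Seebach dioxolanone, self-regeneration of stereocentres) should give the cis isomer preferentially, the acetal centre being set 2S under the influence of the malic acid centre and secured by crystallisation.

Step 2
Reactants: 3 4-(benzyloxy)-3-methoxybenzyl alcohol
Product: 4 4-(benzyloxy)-3-methoxybenzyl bromide
Conditions: PBr3, Et2O, 0 °C; used at once
Reagents that add atoms: phosphorus tribromide, BrP(Br)Br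
Why: PBr3 converts the primary benzylic alcohol into the bromide through a phosphite ester and SN2 displacement by bromide; no stereocentre is involved.

Step 3
Reactants: 2 2-[(2S,4S)-2-tert-butyl-5-oxo-1,3-dioxolan-4-yl]acetic acid; 4 4-(benzyloxy)-3-methoxybenzyl bromide
Product: 5 2-[(2S,4S)-4-[4-(benzyloxy)-3-methoxybenzyl]-2-tert-butyl-5-oxo-1,3-dioxolan-4-yl]acetic acid (benzyl trans to tert-butyl)
Conditions: LiN(SiMe3)2 (2.2 equiv), THF, −78 °C; then 4, −78 → −30 °C; aq. HCl
Reagents that add atoms: none
Why: Double deprotonation gives the carboxylate–dioxolanone enolate, which is alkylated on the face away from the tert-butyl group (Seebach alkylation with self-regeneration of the stereocentre), so the ring D benzyl group replaces H with retention and the quaternary centre that becomes C4 is set S.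

Step 4
Reactants: 5 benzylated dioxolanone acid
Product: 6 (3S)-3-[4-(benzyloxy)-3-methoxybenzyl]-3-hydroxy-4-methoxy-4-oxobutanoic acid
Conditions: NaOMe (2.2 equiv), MeOH, 0 → 23 °C; aq. HCl
Reagents that add atoms: sodium methoxide, [Na+].[O-]C
Why: Methoxide opens the acylal-type lactone (transesterification) and the resulting hemiacetal alkoxide loses pivalaldehyde, which leaves the methyl ester at the carbon that becomes C5, the free tertiary alcohol and the untouched side-chain carboxylate; the quaternary centre is not affected.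

Step 5
Reactants: 6 hydroxy acid monoester; 7 (R)-4-benzyl-1,3-oxazolidin-2-one
Product: 9 methyl (2S)-2-[4-(benzyloxy)-3-methoxybenzyl]-4-[(4R)-4-benzyl-2-oxo-1,3-oxazolidin-3-yl]-2-hydroxy-4-oxobutanoate, via pivalic mixed anhydride 8 (not isolated)
Conditions: t-BuCOCl, Et3N, THF, −20 °C; then LiCl, 7, −20 → 23 °C
Reagents that add atoms: none
Why: Mixed-anhydride N-acylation of the oxazolidinone under LiCl/Et3N activation, in which 8 reacts at its less hindered carbonyl while the tertiary alcohol and the α-quaternary methyl ester stay inert.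

Step 6
Reactants: 9 hydroxy imide
Product: 10 methyl (2S)-2-[4-(benzyloxy)-3-methoxybenzyl]-4-[(4R)-4-benzyl-2-oxo-1,3-oxazolidin-3-yl]-4-oxo-2-(triethylsilyloxy)butanoate
Conditions: Et3SiOTf, 2,6-lutidine, CH2Cl2, −78 → 0 °C
Reagents that add atoms: triethylsilyl trifluoromethanesulfonate, CC[Si](CC)(CC)OS(=O)(=O)C(F)(F)F
Why: Silylation of the tertiary alcohol with a silyl triflate and a hindered pyridine base masks the β-hydroxyl so that the imide can later be enolised without retro-aldol cleavage of the C3–C4 bond.

Step 7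
Reactants: 11 divanillin
Product: 12 6-(benzyloxy)-6'-hydroxy-5,5'-dimethoxybiphenyl-3,3'-dicarbaldehyde
Conditions: BnBr (1.0 equiv), K2CO3 (1.0 equiv), DMF, 23 °C; chromatography, 11 recovered
Reagents that add atoms: benzyl bromide, BrCc1ccccc1
Why: Williamson ether synthesis on the biphenol monoanion: the first phenoxide is stabilised by the hydrogen bond from the neighbouring phenol and the second deprotonation is harder, so one equivalent of base and bromide should favour the mono-ether, which is separated from di-ether and unreacted 11.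

Step 8
Reactants: 12 divanillin mono-benzyl ether
Product: 13 2'-(benzyloxy)-5,5'-diformyl-3,3'-dimethoxybiphenyl-2-yl methanesulfonate (ring B: OBn; ring C: OMs)
Conditions: MsCl, Et3N, CH2Cl2, 0 °C
Reagents that add atoms: methanesulfonyl chloride, CS(=O)(=O)Cl
Why: Sulfonylation of the remaining hindered phenol (through sulfene from MsCl/Et3N) installs the electron-withdrawing group that later keeps the ring C arm from ionising; the aldehydes are inert.

Step 9
Reactants: 13 benzyl ether mesylate dialdehyde; 10 silylated imide (2.4 equiv)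
Product: 15 two-fold anti-aldol adduct of 13 (both arms 2R,3R,4S; C2–OH free; C4–OSiEt3), via bis(trimethylsilyl ether) 14 (not isolated)
Conditions: MgCl2 (0.4 equiv), Et3N (4 equiv), Me3SiCl (3 equiv), EtOAc, 23 °C; then 1 M HCl–THF (1:5), 23 °C, 20 min
Reagents that add atoms: none
Why: Magnesium chloride-catalysed anti-aldol of the N-acyloxazolidinone (Evans anti-aldol; soft enolisation with Et3N, silyl transfer from Me3SiCl turns the catalyst over): the magnesium-chelated Z-enolate adds to each aromatic aldehyde through a boat transition state, which gives the anti relation of C2–OH and C3–C4, and the aldehyde enters on the enolate face remote from the auxiliary benzyl group, which sets 3R and with it 2R on both arms; dilute acid then cleaves only the trimethylsilyl ethers.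

Step 10
Reactants: 15 two-fold anti-aldol adduct
Product: 17 bis(β-hydroxy acid) (auxiliaries removed; both arms 2R,3R,4S), via bis(peroxy acid) 16 (not isolated)
Conditions: LiOH, H2O2, THF–H2O (3:1), 0 °C; aq. Na2SO3; HCl to pH 3
Reagents that add atoms: hydrogen peroxide (as lithium hydroperoxide), OO
Why: Lithium hydroperoxide attacks the exocyclic imide carbonyl selectively (Evans auxiliary cleavage), the peroxy acid 16 being reduced by sulfite, while the α-quaternary methyl ester, the silyl ether and the aryl mesylate should not react at 0 °C; C3 is not epimerised because the carboxylate forms directly.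

Step 11
Reactants: 17 bis(β-hydroxy acid)
Product: 19 bis(lactol acid) (2R,3R,4S; C5 anomeric mixture; C4–OSiEt3), via bis(hydroxy aldehyde) 18 (not isolated)
Conditions: i-Bu2AlH (excess), CH2Cl2–THF, −78 °C; aq. potassium sodium tartrate, then pH 4
Reagents that add atoms: none
Why: Partial reduction of the ester by i-Bu2AlH at −78 °C (the tetrahedral aluminium hemiacetal survives until work-up) gives the aldehyde 18, which the C2 hydroxyl captures as the five-membered lactol, so the O1–C5 bond forms with retention at C2; the acid on C3 sits as an aluminium carboxylate that is not reduced at this temperature and, not being an alcohol, cannot compete for C5.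

Step 12
Reactants: 19 bis(lactol acid)
Product: 20 bis(tetrahydrofuran acid): both arms (2R,3R,4S)-2-aryl-4-[4-(benzyloxy)-3-methoxybenzyl]-4-(triethylsilyloxy)oxolane-3-carboxylic acid
Conditions: Et3SiH, BF3·OEt2, CH2Cl2, −78 → −30 °C
Reagents that add atoms: none
Why: Ionic hydrogenation of the lactol (Et3SiH/BF3·OEt2, Kishi-type reduction): the anomeric hydroxyl ionises to the ring oxocarbenium ion, which the silane reduces to the C5 methylene; the O1–C2 bond is not involved, so the all-cis 2R,3R,4S rings are kept, and at low temperature the benzylic ether of the benzyl-protected arm should not ionise.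

Step 13
Reactants: 20 bis(tetrahydrofuran acid)
Product: 21 bis(tetrahydrofuran) diol: both arms with C3–CH2OH and C4–OSiEt3
Conditions: BH3·THF, THF, 0 → 23 °C; MeOH, then H2O
Reagents that add atoms: none
Why: Borane reduces the carboxylic acids chemoselectively (through acyloxyboranes) to the C3 hydroxymethyl groups; ethers, the silyl ether and the aryl mesylate are inert to this electrophilic hydride.

Step 14
Reactants: 21 bis(tetrahydrofuran) diol
Product: 22 bis(all-cis tetrahydrofuran) tetraol as tris(benzyl ether) monomesylate (C4–OH free on both arms)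
Conditions: HF·pyridine, pyridine, THF, 0 → 23 °C
Reagents that add atoms: none
Why: Fluoride-mediated desilylation with buffered HF·pyridine frees the two tertiary alcohols without base, so the aryl mesylate and the benzylic ethers are kept.

Step 15
Reactants: 22 tris(benzyl ether) monomesylate
Product: 23 5,5'-linked bis(all-cis tetrahydrofuran) monomesylate (ring B and both ring D phenols free; ring C as OMs)
Conditions: H2 (1 atm), Pd/C, EtOAc–EtOH, 23 °C
Reagents that add atoms: none
Why: Catalytic hydrogenolysis of the three aryl benzyl ethers over Pd/C under neutral conditions; the aryl mesylate is not reduced and the cyclic benzylic C2–O1 bonds should cleave much more slowly than ArO–CH2Ph, so the reaction is stopped after uptake of three equivalents.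

Step 16
Reactants: 23 bis(all-cis tetrahydrofuran) monomesylate
Product: 25 target monomesylate (ring B arm as 1'S,2'S,3'S tetralin; ring C arm unchanged 2R,3R,4S tetrahydrofuran; ring C phenol as OMs), via para-quinone methide 24 (not isolated)
Conditions: CF3CO2H (2 equiv), (CF3)2CHOH, 0 °C; aq. NaHCO3
Reagents that add atoms: none
Why: The acid protonates O1 of the arm whose ring B carries the free para-phenol; heterolysis of C2–O1 is pushed by that phenol and gives the para-quinone methide 24 with C5 released as CH2OH, whereas the mesylate on ring C withholds this assistance from the other arm, whose ring and C2 centre stay as they are. Ring D then attacks the methide carbon through its carbon para to OMe (ortho to the benzylic CH2) and rearomatisation gives C1'–C8a'; the closest known reaction is the acid-promoted isomerisation of 2-aryl-4-benzyl-4-hydroxytetrahydrofuran lignans to 1-aryltetralins, an intramolecular Friedel–Crafts alkylation. The tetralin ring closes in a 6-exo-trig mode onto the exocyclic methide carbon. C1' is the only new stereocentre: in the chair-like transition state the biaryl group takes the pseudo-equatorial position trans to the CH2OH on the neighbouring C2', which gives 1'S, while C2' and C3' keep the configuration of C3 and C4. The step needs arm selectivity (OH against OMs para to the benzylic carbon), site selectivity on ring D (the position para to OMe is activated and less crowded than the one between CH2 and OMe) and must outrun reclosure to a tetrahydrofuran, which is reversible while the C–C bond formation is not.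

Step 17
Reactants: 25 target monomesylate
Product: 26 CNP0344108.1
Conditions: KOH, MeOH–H2O (3:1), 50 °C, argon; dilute HCl to pH 5
Reagents that add atoms: none
Why: Hydroxide attacks sulfur of the aryl methanesulfonate (saponification of a sulfonate ester, S–O cleavage) and releases the ring C phenoxide, which is protonated on work-up; at 50 °C under argon no stereocentre should be touched.

**Compound list**

1 | (S)-malic acid | O[C@@H](CC(O)=O)C(O)=O | starting material
2 | 2-[(2S,4S)-2-tert-butyl-5-oxo-1,3-dioxolan-4-yl]acetic acid (cis) | OC(=O)C[C@@H]1O[C@H](C(C)(C)C)OC1=O | intermediate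
3 | 4-(benzyloxy)-3-methoxybenzyl alcohol | COc1cc(CO)ccc1OCc1ccccc1 | starting material
4 | 4-(benzyloxy)-3-methoxybenzyl bromide | COc1cc(CBr)ccc1OCc1ccccc1 | intermediate
5 | 2-[(2S,4S)-4-[4-(benzyloxy)-3-methoxybenzyl]-2-tert-butyl-5-oxo-1,3-dioxolan-4-yl]acetic acid | OC(=O)C[C@]1(Cc2ccc(OCc3ccccc3)c(OC)c2)O[C@H](C(C)(C)C)OC1=O | intermediate
6 | (3S)-3-[4-(benzyloxy)-3-methoxybenzyl]-3-hydroxy-4-methoxy-4-oxobutanoic acid | OC(=O)C[C@@](O)(Cc1ccc(OCc2ccccc2)c(OC)c1)C(=O)OC | intermediate
7 | (R)-4-benzyl-1,3-oxazolidin-2-one | O=C1N[C@H](Cc2ccccc2)CO1 | starting material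
8 | pivalic mixed anhydride of 6 (formed in the flask) | CC(C)(C)C(=O)OC(=O)C[C@@](O)(Cc1ccc(OCc2ccccc2)c(OC)c1)C(=O)OC | intermediate
9 | methyl (2S)-2-[4-(benzyloxy)-3-methoxybenzyl]-4-[(4R)-4-benzyl-2-oxo-1,3-oxazolidin-3-yl]-2-hydroxy-4-oxobutanoate | COC(=O)[C@](O)(Cc1ccc(OCc2ccccc2)c(OC)c1)CC(=O)N1[C@H](Cc2ccccc2)COC1=O | intermediate
10 | triethylsilyl ether of 9 at the tertiary carbinol (2S) | COC(=O)[C@](O[Si](CC)(CC)CC)(Cc1ccc(OCc2ccccc2)c(OC)c1)CC(=O)N1[C@H](Cc2ccccc2)COC1=O | intermediate
11 | divanillin (6,6'-dihydroxy-5,5'-dimethoxybiphenyl-3,3'-dicarbaldehyde) | COc1cc(C=O)cc(-c2cc(C=O)cc(OC)c2O)c1O | starting material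
12 | 6-(benzyloxy)-6'-hydroxy-5,5'-dimethoxybiphenyl-3,3'-dicarbaldehyde | COc1cc(C=O)cc(-c2cc(C=O)cc(OC)c2OCc2ccccc2)c1O | intermediate
13 | 2'-(benzyloxy)-5,5'-diformyl-3,3'-dimethoxybiphenyl-2-yl methanesulfonate | COc1cc(C=O)cc(-c2cc(C=O)cc(OC)c2OCc2ccccc2)c1OS(C)(=O)=O | intermediate
14 | bis(trimethylsilyl ether) of 15 at both C2 oxygens (formed in the flask) | COc1cc([C@H](O[Si](C)(C)C)[C@@H](C(=O)N2[C@H](Cc3ccccc3)COC2=O)[C@@](O[Si](CC)(CC)CC)(Cc2ccc(OCc3ccccc3)c(OC)c2)C(=O)OC)cc(-c2cc([C@H](O[Si](C)(C)C)[C@@H](C(=O)N3[C@H](Cc4ccccc4)COC3=O)[C@@](O[Si](CC)(CC)CC)(Cc3ccc(OCc4ccccc4)c(OC)c3)C(=O)OC)cc(OC)c2OCc2ccccc2)c1OS(C)(=O)=O | intermediate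
15 | two-fold anti-aldol adduct: on ring C (OMs) and ring B (OBn) of 13 each former CHO carbon is C2 of a chain (2R)-CH(OH)–(3R)-CH(CO-Xc)–(4S)-C(OSiEt3)(CH2Ar)–CO2Me, Xc = (4R)-4-benzyl-2-oxo-1,3-oxazolidin-3-yl, Ar = 4-benzyloxy-3-methoxyphenyl | COc1cc([C@H](O)[C@@H](C(=O)N2[C@H](Cc3ccccc3)COC2=O)[C@@](O[Si](CC)(CC)CC)(Cc2ccc(OCc3ccccc3)c(OC)c2)C(=O)OC)cc(-c2cc([C@H](O)[C@@H](C(=O)N3[C@H](Cc4ccccc4)COC3=O)[C@@](O[Si](CC)(CC)CC)(Cc3ccc(OCc4ccccc4)c(OC)c3)C(=O)OC)cc(OC)c2OCc2ccccc2)c1OS(C)(=O)=O | intermediate
16 | bis(peroxy acid): 15 with both CO-Xc groups as CO3H (formed in the flask) | COc1cc([C@H](O)[C@@H](C(=O)OO)[C@@](O[Si](CC)(CC)CC)(Cc2ccc(OCc3ccccc3)c(OC)c2)C(=O)OC)cc(-c2cc([C@H](O)[C@@H](C(=O)OO)[C@@](O[Si](CC)(CC)CC)(Cc3ccc(OCc4ccccc4)c(OC)c3)C(=O)OC)cc(OC)c2OCc2ccccc2)c1OS(C)(=O)=O | intermediate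
17 | bis(β-hydroxy acid): 15 with both CO-Xc groups as CO2H (each arm 2R,3R,4S) | COc1cc([C@H](O)[C@@H](C(=O)O)[C@@](O[Si](CC)(CC)CC)(Cc2ccc(OCc3ccccc3)c(OC)c2)C(=O)OC)cc(-c2cc([C@H](O)[C@@H](C(=O)O)[C@@](O[Si](CC)(CC)CC)(Cc3ccc(OCc4ccccc4)c(OC)c3)C(=O)OC)cc(OC)c2OCc2ccccc2)c1OS(C)(=O)=O | intermediate
18 | bis(hydroxy aldehyde): 17 with both CO2Me groups as CHO (formed in the flask) | COc1cc([C@H](O)[C@@H](C(=O)O)[C@@](O[Si](CC)(CC)CC)(Cc2ccc(OCc3ccccc3)c(OC)c2)C=O)cc(-c2cc([C@H](O)[C@@H](C(=O)O)[C@@](O[Si](CC)(CC)CC)(Cc3ccc(OCc4ccccc4)c(OC)c3)C=O)cc(OC)c2OCc2ccccc2)c1OS(C)(=O)=O | intermediate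
19 | bis(lactol acid): each arm (2R,3R,4S)-2-aryl-4-[4-(benzyloxy)-3-methoxybenzyl]-5-hydroxy-4-(triethylsilyloxy)oxolane-3-carboxylic acid, C5 anomers | COc1cc([C@@H]2OC(O)[C@](O[Si](CC)(CC)CC)(Cc3ccc(OCc4ccccc4)c(OC)c3)[C@@H]2C(=O)O)cc(-c2cc([C@@H]3OC(O)[C@](O[Si](CC)(CC)CC)(Cc4ccc(OCc5ccccc5)c(OC)c4)[C@@H]3C(=O)O)cc(OC)c2OCc2ccccc2)c1OS(C)(=O)=O | intermediate
20 | bis(tetrahydrofuran acid): as 19 with C5 as CH2 (each arm 2R,3R,4S, all-cis) | COc1cc([C@@H]2OC[C@](O[Si](CC)(CC)CC)(Cc3ccc(OCc4ccccc4)c(OC)c3)[C@@H]2C(=O)O)cc(-c2cc([C@@H]3OC[C@](O[Si](CC)(CC)CC)(Cc4ccc(OCc5ccccc5)c(OC)c4)[C@@H]3C(=O)O)cc(OC)c2OCc2ccccc2)c1OS(C)(=O)=O | intermediate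
21 | bis(tetrahydrofuran) diol: as 20 with both CO2H groups as CH2OH | COc1cc([C@@H]2OC[C@](O[Si](CC)(CC)CC)(Cc3ccc(OCc4ccccc4)c(OC)c3)[C@@H]2CO)cc(-c2cc([C@@H]3OC[C@](O[Si](CC)(CC)CC)(Cc4ccc(OCc5ccccc5)c(OC)c4)[C@@H]3CO)cc(OC)c2OCc2ccccc2)c1OS(C)(=O)=O | intermediate
22 | bis(all-cis tetrahydrofuran) tetraol, tris(benzyl ether) monomesylate: as 21 with both C4–OH free | COc1cc([C@@H]2OC[C@](O)(Cc3ccc(OCc4ccccc4)c(OC)c3)[C@@H]2CO)cc(-c2cc([C@@H]3OC[C@](O)(Cc4ccc(OCc5ccccc5)c(OC)c4)[C@@H]3CO)cc(OC)c2OCc2ccccc2)c1OS(C)(=O)=O | intermediate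
23 | 5,5'-linked bis[(2R,3R,4S)-all-cis tetrahydrofuran] monomesylate (key-step precursor; ring B OH, ring C OMs) | COc1cc([C@@H]2OC[C@](O)(Cc3ccc(O)c(OC)c3)[C@@H]2CO)cc(-c2cc([C@@H]3OC[C@](O)(Cc4ccc(O)c(OC)c4)[C@@H]3CO)cc(OC)c2O)c1OS(C)(=O)=O | intermediate
24 | para-quinone methide from ring B after opening of C2–O1 of its arm, C3 and C4 unchanged (formed in the flask) | COc1cc([C@@H]2OC[C@](O)(Cc3ccc(O)c(OC)c3)[C@@H]2CO)cc(C2=CC(=C[C@@H](CO)[C@](O)(CO)Cc3ccc(O)c(OC)c3)C=C(OC)C2=O)c1OS(C)(=O)=O | intermediate
25 | target monomesylate (1'S,2'S,3'S tetralin on ring B; 2R,3R,4S tetrahydrofuran on ring C; ring C phenol as OMs) | COc1cc([C@@H]2OC[C@](O)(Cc3ccc(O)c(OC)c3)[C@@H]2CO)cc(-c2cc([C@H]3c4cc(O)c(OC)cc4C[C@@](O)(CO)[C@@H]3CO)cc(OC)c2O)c1OS(C)(=O)=O | intermediate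
26 | CNP0344108.1 | COc1cc(C[C@@]2(O)CO[C@@H](c3cc(OC)c(O)c(-c4cc([C@H]5c6cc(O)c(OC)cc6C[C@@](O)(CO)[C@@H]5CO)cc(OC)c4O)c3)[C@H]2CO)ccc1O | target

**Step count**

Total step count: 17.
Longest linear sequence: 14 steps (1 → 2 → 5 → 6 → 9 → 10 → 15 → 17 → 19 → 20 → 21 → 22 → 23 → 25 → 26; steps 1, 3–6, 9–17).

**Steps most likely to fail**

Step 9. Enolisation of the neopentyl-type imide may be slow, the enolate may lose its β-silyloxy group, and the bias of the C4 centre may oppose the auxiliary; any of these would leave mono-adduct or erode the anti selectivity on one of the two arms. The fallback sets out from 10 and 13 and comes back at 15. The dibutylboron Z-enolate of 10 is preformed (n-Bu2BOTf, i-Pr2NEt, CH2Cl2, 0 °C) and added at −78 °C to 13 that has been complexed with Et2AlCl. The C–C bond then forms through an open transition state (the Lewis-acid-mediated anti variant of the Evans aldol), in which the boron-chelated enolate should show the same face to the bound aldehyde, and no amine base is present while the enolate waits. Oxidative work-up gives 15 directly, so this fallback makes no new compound (F0).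

Step 16. The mesylated arm may ionise in part (epimerisation at its C2 to the 2,3-trans ring, or a second cyclisation), the quinone methide may be intercepted by a phenol of another molecule, or the opened arm may reclose to a 2,3-trans tetrahydrofuran that then reacts slowly. The fallback sets out from 22 and comes back at 25: the ring switch is run before the phenols are freed. A Lewis acid (Sc(OTf)3 cat. or BF3·OEt2, CH2Cl2, −40 → 0 °C) should ionise only the arm whose ring B carries the electron-releasing benzyl ether, through a para-benzyloxybenzyl cation and not a quinone methide. The ring D benzyl ether closes onto it para to OMe to give the tetralin tris(benzyl ether) F1. Hydrogenolysis of F1 (H2, Pd/C, EtOAc–EtOH) then gives 25, at a stage where the only remaining cyclic benzylic ether sits on the deactivated ring C.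

Step 11. The intermediate aldehyde may be over-reduced to the diol, or the reduction may stall when the aluminium carboxylate aggregates. The fallback sets out from 17 and comes back at 19. The lactone is closed first (PPTS, toluene, 70 °C, methanol distilled off) to the bis(γ-lactone acid) F2. F2 is then reduced with disiamylborane (Sia2BH, THF, 0 → 23 °C; then H2O2, aq. NaOAc), a dialkylborane reduction that stops at the lactol and leaves carboxylic acids alone.

**Further compounds**

F0 | step 9 | none | none
F1 | step 16 | tetralin tris(benzyl ether): 22 in which the ring B arm has become the 1'S,2'S,3'S tetralin (7'-OBn, 6'-OMe) | COc1cc([C@@H]2OC[C@](O)(Cc3ccc(OCc4ccccc4)c(OC)c3)[C@@H]2CO)cc(-c2cc([C@H]3c4cc(OCc5ccccc5)c(OC)cc4C[C@@](O)(CO)[C@@H]3CO)cc(OC)c2OCc2ccccc2)c1OS(C)(=O)=O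
F2 | step 11 | bis(γ-lactone acid): each arm (2R,3R,4S)-2-aryl-4-[4-(benzyloxy)-3-methoxybenzyl]-5-oxo-4-(triethylsilyloxy)oxolane-3-carboxylic acid | COc1cc([C@@H]2OC(=O)[C@](O[Si](CC)(CC)CC)(Cc3ccc(OCc4ccccc4)c(OC)c3)[C@@H]2C(=O)O)cc(-c2cc([C@@H]3OC(=O)[C@](O[Si](CC)(CC)CC)(Cc4ccc(OCc5ccccc5)c(OC)c4)[C@@H]3C(=O)O)cc(OC)c2OCc2ccccc2)c1OS(C)(=O)=O
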